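**Retrosynthetic overview**

- Elemane numbering is used: ring C5–C10, C10 quaternary (C14 methyl, C1=C2 vinyl), C8 acyloxy, C7 carrying C11(=C13H2)C12O2H, C6 carbinol, C5 carrying C4(=C3H2)C15H2OH. The strategy rests on the C6 carbinol trans to C7 with its C11=C13 methylene, a homoallylic alcohol on the cyclohexane, which is the retron of a carbonyl-ene reaction.
- Late stage: the C8 ester comes from a Z-acetoxy acid made from 3-methylfuran-2(5H)-one; the C12 acid comes from the isopropenyl methyl (SeO2, then NaClO2); silyl groups are removed last.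
- Key disconnection C6–C7: type 1 carbonyl-ene closure of an acyclic C6 aldehyde onto the C7=C11 dimethyl alkene. This is the only ring-forming event (cyclohexane C5–C10).
- The aldehyde comes from a chair Ireland–Claisen rearrangement forming C5–C10 (sets C5, C10). The (E)-allylic alcohol comes from a vinylogous Mukaiyama aldol of 3-methylbut-2-enal (sets C8); the acid partner comes from monomethyl itaconate.

Key step: step 12

Assumption: the sense of induction of the chiral bisphosphoramide (step 2) and of the chiral bromoborane (step 9) is taken from the usual transition-state models for these reagent classes; if either proved opposite, the antipodal reagent would be used with no other change.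

**Route**

Step 1
Reactants: 1 methyl 3-methylbut-2-enoate
Product: 2 tert-butyl{[(1Z)-1-methoxy-3-methylbuta-1,3-dien-1-yl]oxy}dimethylsilane
Conditions: LiN(i-Pr)2, THF, −78 °C; then TBSCl, DMPU, −78 °C to rt
Reagents that add atoms: tert-butylchlorodimethylsilane, CC(C)(C)[Si](C)(C)Cl
Why: γ-Deprotonation of the senecioate and O-silylation of the lithium dienolate (silyl ketene acetal formation) should give the extended silyl dienolate needed for a vinylogous Mukaiyama aldol reaction.

Step 2
Reactants: 2 tert-butyl{[(1Z)-1-methoxy-3-methylbuta-1,3-dien-1-yl]oxy}dimethylsilane; 3 3-methylbut-2-enal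
Product: 4 methyl (2E,5S)-5-hydroxy-3,7-dimethylocta-2,6-dienoate
Conditions: SiCl4 (1.1 equiv), (S,S)-binaphthyl-2,2'-diamine-derived bisphosphoramide with pentane-1,5-diyl tether (2 mol %), i-Pr2NEt (10 mol %), CH2Cl2, −78 °C; aq. NaHCO3
Reagents that add atoms: none
Why: In this Lewis-base-activated SiCl4 vinylogous Mukaiyama aldol the phosphoramide-bound trichlorosilyl cation activates the enal for 1,2-attack by the γ-carbon of the dienolate, which should give the (E)-enoate and set C8 (S) by catalyst control of the aldehyde face.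

Step 3
Reactants: 4 methyl (2E,5S)-5-hydroxy-3,7-dimethylocta-2,6-dienoate
Product: 5 methyl (2E,5S)-3,7-dimethyl-5-(triethylsilyloxy)octa-2,6-dienoate
Conditions: TESCl, imidazole, DMF, 0 °C
Reagents that add atoms: chlorotriethylsilane, CC[Si](Cl)(CC)CC
Why: Standard imidazole-promoted silylation of a secondary allylic alcohol gives a weakly Lewis-basic triethylsilyl ether that can later be cleaved in the presence of tert-butyldimethylsilyl ethers.

Step 4
Reactants: 5 methyl (2E,5S)-3,7-dimethyl-5-(triethylsilyloxy)octa-2,6-dienoate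
Product: 6 (2E,5S)-3,7-dimethyl-5-(triethylsilyloxy)octa-2,6-dien-1-ol
Conditions: i-Bu2AlH (2.5 equiv), CH2Cl2, −78 °C; aq. KNaC4H4O6
Reagents that add atoms: none
Why: 1,2-Reduction of the α,β-unsaturated ester by i-Bu2AlH at low temperature should give the (E)-allylic alcohol without touching the silyl ether or the alkene geometry.

Step 5
Reactants: 7 4-methyl hydrogen itaconate (4-methoxy-2-methylidene-4-oxobutanoic acid)
Product: 9 methyl 3-(hydroxymethyl)but-3-enoate, via mixed carbonic anhydride 8 (not isolated)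
Conditions: i-BuOCOCl, N-methylmorpholine, THF, −15 °C; then NaBH4, H2O, 0 °C
Reagents that add atoms: none
Why: Activation of the conjugated acid as a mixed carbonic anhydride followed by NaBH4 reduction reduces the carboxyl group chemoselectively in the presence of the methyl ester.

Step 6
Reactants: 9 methyl 3-(hydroxymethyl)but-3-enoate
Product: 10 methyl 3-{[(tert-butyldimethylsilyl)oxy]methyl}but-3-enoate
Conditions: TBSCl, imidazole, CH2Cl2, 0 °C to rt
Reagents that add atoms: tert-butylchlorodimethylsilane, CC(C)(C)[Si](C)(C)Cl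
Why: Imidazole-promoted silylation of the primary allylic alcohol, carried out at once, prevents lactonisation of the γ-hydroxy ester.

Step 7
Reactants: 10 methyl 3-{[(tert-butyldimethylsilyl)oxy]methyl}but-3-enoate
Product: 11 3-{[(tert-butyldimethylsilyl)oxy]methyl}but-3-enoic acid
Conditions: LiOH, THF/H2O (3:1), 0 °C; aq. HCl to pH 4
Reagents that add atoms: lithium hydroxide, [Li+].[OH-]
Why: Cold saponification of the methyl ester should be faster than base-mediated migration of the β,γ-double bond into conjugation, and the silyl ether survives the mild acidification.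

Step 8
Reactants: 6 (2E,5S)-3,7-dimethyl-5-(triethylsilyloxy)octa-2,6-dien-1-ol; 11 3-{[(tert-butyldimethylsilyl)oxy]methyl}but-3-enoic acid
Product: 12 (2E,5S)-3,7-dimethyl-5-(triethylsilyloxy)octa-2,6-dien-1-yl 3-{[(tert-butyldimethylsilyl)oxy]methyl}but-3-enoate
Conditions: DCC, DMAP (5 mol %), CH2Cl2, −10 to 0 °C
Reagents that add atoms: none
Why: Steglich esterification with only catalytic DMAP at low temperature couples the primary allylic alcohol with the β,γ-unsaturated acid without moving the double bond into conjugation.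

Step 9
Reactants: 12 (2E,5S)-3,7-dimethyl-5-(triethylsilyloxy)octa-2,6-dien-1-yl 3-{[(tert-butyldimethylsilyl)oxy]methyl}but-3-enoate
Product: 14 (2S,3S,5S)-3-ethenyl-3,7-dimethyl-2-[3-(tert-butyldimethylsilyloxy)prop-1-en-2-yl]-5-(triethylsilyloxy)oct-6-enoic acid, via chiral boron ketene acetal 13 (not isolated)
Conditions: (4R,5R)-2-bromo-1,3-bis{[3,5-bis(trifluoromethyl)phenyl]sulfonyl}-4,5-diphenyl-1,3,2-diazaborolidine (1.5 equiv), i-Pr2NEt (2 equiv), CH2Cl2, −78 °C; then −20 to 4 °C, several days; aqueous work-up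
Reagents that add atoms: none
Why: In this enantioselective Ireland–Claisen rearrangement, soft enolisation should give the boron dienolate with the 2-propenyl substituent cis to O–B, and the chair [3,3] shift of the (E)-allyl unit (C14 methyl axial, C9 chain and C5 arm equatorial) then fixes the C5/C10 relative configuration while the C2-symmetric diazaborolidine selects the chair face, giving 5S,10S.

Step 10
Reactants: 14 (2S,3S,5S)-3-ethenyl-3,7-dimethyl-2-[3-(tert-butyldimethylsilyloxy)prop-1-en-2-yl]-5-(triethylsilyloxy)oct-6-enoic acid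
Product: 15 (2S,3S,5S)-3-ethenyl-3,7-dimethyl-2-[3-(tert-butyldimethylsilyloxy)prop-1-en-2-yl]-5-(triethylsilyloxy)oct-6-en-1-ol
Conditions: LiAlH4, Et2O, 0 °C to rt
Reagents that add atoms: none
Why: Hydride reduction with LiAlH4 converts the hindered carboxylic acid to the primary alcohol and leaves the isolated alkenes and silyl ethers untouched.

Step 11
Reactants: 15 (2S,3S,5S)-3-ethenyl-3,7-dimethyl-2-[3-(tert-butyldimethylsilyloxy)prop-1-en-2-yl]-5-(triethylsilyloxy)oct-6-en-1-ol
Product: 16 (2S,3S,5S)-3-ethenyl-3,7-dimethyl-2-[3-(tert-butyldimethylsilyloxy)prop-1-en-2-yl]-5-(triethylsilyloxy)oct-6-enal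
Conditions: Dess–Martin periodinane, NaHCO3, CH2Cl2, 0 °C; used at once
Reagents that add atoms: none
Why: Buffered Dess–Martin oxidation gives the aldehyde under neutral, non-enolising conditions, so the β,γ-unsaturated α-stereocentre C5 should be preserved.

Step 12
Reactants: 16 (2S,3S,5S)-3-ethenyl-3,7-dimethyl-2-[3-(tert-butyldimethylsilyloxy)prop-1-en-2-yl]-5-(triethylsilyloxy)oct-6-enal
Product: 17 (5S,6R,7S,8S,10S)-15-(tert-butyldimethylsilyloxy)-8-(triethylsilyloxy)elema-1,3,11(13)-trien-6-ol (cyclohexanol with equatorial C6–OH trans to the C7 isopropenyl group and cis to the C5 arm)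
Conditions: Me2AlCl (2.0 equiv), CH2Cl2, −78 °C; aq. KNaC4H4O6
Reagents that add atoms: none
Why: Me2AlCl binds the C6 aldehyde oxygen, the nucleophilic C7=C11 alkene attacks C6 through C7, and a hydrogen of a C11 methyl passes to oxygen in a six-membered ene transition state (concerted or via a tight C11 cation); the resulting aluminium alkoxide loses methane, so no free acid is left to promote side reactions. The closest known reaction is the Lewis-acid type 1 intramolecular carbonyl-ene cyclisation of citronellal to isopulegol. The cyclohexane C5–C10 closes in a 6-exo mode with respect to both the C=O and the C=C bond, C6 bonding to the proximal alkene carbon C7 and C11 staying exocyclic. C7 is set by the chair in which the cis-1,3 related C8 silyl ether and C10 vinyl are both equatorial, which places the C7–C11 bond equatorial with C8–H eclipsing the alkene (least allylic strain); C6 is set by the equatorial position of the aluminium-bound oxygen, the axial alternative being blocked by a 1,3-diaxial contact with the axial C10 methyl. The step needs C6–O trans to C7 and cis to the C5 arm (6R,7S) and reaction at the trisubstituted alkene only; the lower nucleophilicity of the vinyl and C3=C4 groups and the unfavourable ring sizes they would give secure the latter, while low temperature and the proton-scavenging Al–CH3 bond protect the epimerisable C5 and the allylic silyl ether.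

Step 13
Reactants: 17 (5S,6R,7S,8S,10S)-15-(tert-butyldimethylsilyloxy)-8-(triethylsilyloxy)elema-1,3,11(13)-trien-6-ol
Product: 18 (5S,6R,7R,8S,10S)-6,15-bis(tert-butyldimethylsilyloxy)-8-(triethylsilyloxy)elema-1,3,11(13)-triene (7R by priority change only; no centre is inverted)
Conditions: TBSOTf, 2,6-lutidine, CH2Cl2, −78 to 0 °C
Reagents that add atoms: tert-butyldimethylsilyl trifluoromethanesulfonate, CC(C)(C)[Si](C)(C)OS(=O)(=O)C(F)(F)F
Why: Silylation of the hindered equatorial C6 alcohol with the reactive silyl triflate masks it so that C8 can later be acylated selectively and the future C12 carboxyl cannot lactonise onto C6.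

Step 14
Reactants: 18 (5S,6R,7R,8S,10S)-6,15-bis(tert-butyldimethylsilyloxy)-8-(triethylsilyloxy)elema-1,3,11(13)-triene
Product: 20 (5S,6R,7R,8S,10S)-6,15-bis(tert-butyldimethylsilyloxy)-8-(triethylsilyloxy)elema-1,3,11(13)-trien-12-al, via C12 allylic alcohol 19 (not isolated)
Conditions: SeO2 (0.3 equiv), t-BuOOH, CH2Cl2, 0 °C to rt; then Dess–Martin periodinane, NaHCO3, CH2Cl2, 0 °C
Reagents that add atoms: selenium dioxide, O=[Se]=O (oxygen donor, turned over by tert-butyl hydroperoxide, CC(C)(C)OO)
Why: SeO2 allylic oxidation (ene reaction then [2,3]-sigmatropic shift) should attack the methyl of the electron-richer C11 isopropenyl group in preference to the oxygen-deactivated C3=C4 alkene or a ring methine, and the Dess–Martin oxidation converges the alcohol/aldehyde mixture to the enal.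

Step 15
Reactants: 20 (5S,6R,7R,8S,10S)-6,15-bis(tert-butyldimethylsilyloxy)-8-(triethylsilyloxy)elema-1,3,11(13)-trien-12-al
Product: 21 (5S,6R,7R,8S,10S)-6,15-bis(tert-butyldimethylsilyloxy)-8-hydroxyelema-1,3,11(13)-trien-12-al
Conditions: PPTS (0.2 equiv), MeOH/CH2Cl2 (1:1), 0 °C
Reagents that add atoms: none
Why: Mild acid-catalysed methanolysis cleaves the secondary triethylsilyl ether much faster than the two tert-butyldimethylsilyl ethers, so only the C8 hydroxyl should be freed.

Step 16
Reactants: 22 3-methylfuran-2(5H)-one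
Product: 24 (2Z)-4-acetoxy-2-methylbut-2-enoic acid, via sodium hydroxy-carboxylate 23 (not isolated)
Conditions: NaOH (1.0 equiv), H2O/MeOH, rt; concentrate; then Ac2O, pyridine, DMAP (cat.), 0 °C; aq. HCl to pH 3, 0 °C
Reagents that add atoms: sodium hydroxide, [Na+].[OH-]; acetic anhydride, CC(=O)OC(C)=O
Why: Saponification opens the butenolide to a hydroxy carboxylate whose Z geometry is fixed by the ring it came from, and O-acetylation before acidification prevents relactonisation.

Step 17
Reactants: 21 (5S,6R,7R,8S,10S)-6,15-bis(tert-butyldimethylsilyloxy)-8-hydroxyelema-1,3,11(13)-trien-12-al; 24 (2Z)-4-acetoxy-2-methylbut-2-enoic acid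
Product: 26 (5S,6R,7R,8S,10S)-8-{[(2Z)-4-acetoxy-2-methylbut-2-enoyl]oxy}-6,15-bis(tert-butyldimethylsilyloxy)elema-1,3,11(13)-trien-12-al, via trichlorobenzoyl mixed anhydride 25 (not isolated)
Conditions: 24, 2,4,6-trichlorobenzoyl chloride, Et3N, toluene, rt; then 21, toluene, 70 °C (no nucleophilic catalyst)
Reagents that add atoms: none
Why: Yamaguchi-type esterification through the 2,4,6-trichlorobenzoyl mixed anhydride without a nucleophilic catalyst acylates the C8 alcohol at the less hindered carbonyl and avoids the addition–elimination pathway that would isomerise the Z-enoate.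

Step 18
Reactants: 26 (5S,6R,7R,8S,10S)-8-{[(2Z)-4-acetoxy-2-methylbut-2-enoyl]oxy}-6,15-bis(tert-butyldimethylsilyloxy)elema-1,3,11(13)-trien-12-al
Product: 27 (5S,6R,7R,8S,10S)-8-{[(2Z)-4-acetoxy-2-methylbut-2-enoyl]oxy}-6,15-bis(tert-butyldimethylsilyloxy)elema-1,3,11(13)-trien-12-oic acid
Conditions: NaClO2, NaH2PO4, 2-methylbut-2-ene, t-BuOH/H2O, 0 °C to rt
Reagents that add atoms: sodium chlorite, [Na+].[O-]Cl=O
Why: Pinnick oxidation converts the conjugated aldehyde to the acrylic acid under buffered conditions, the alkene scavenger protecting the C=C bonds from hypochlorous acid.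

Step 19
Reactants: 27 (5S,6R,7R,8S,10S)-8-{[(2Z)-4-acetoxy-2-methylbut-2-enoyl]oxy}-6,15-bis(tert-butyldimethylsilyloxy)elema-1,3,11(13)-trien-12-oic acid
Product: 28 (5S,6R,7S,8S,10S)-8-{[(2Z)-4-acetoxy-2-methylbut-2-enoyl]oxy}-6,15-dihydroxyelema-1,3,11(13)-trien-12-oic acid (CNP0261293.8)
Conditions: HF·pyridine, pyridine, THF, 0 °C to rt; pH 5–6 buffer work-up, cold
Reagents that add atoms: none
Why: Buffered HF·pyridine desilylation removes both silyl ethers without base, so the acetate, the Z-enoate and the C8 ester should not transesterify, and the buffering limits lactonisation of the released C6 hydroxyl onto the acid.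

**Compound list**

1 | methyl 3-methylbut-2-enoate | COC(=O)C=C(C)C | starting material
2 | tert-butyl{[(1Z)-1-methoxy-3-methylbuta-1,3-dien-1-yl]oxy}dimethylsilane | C=C(C)/C=C(\O[Si](C)(C)C(C)(C)C)OC | intermediate
3 | 3-methylbut-2-enal | CC(C)=CC=O | starting material
4 | methyl (2E,5S)-5-hydroxy-3,7-dimethylocta-2,6-dienoate | COC(=O)/C=C(\C)C[C@H](O)C=C(C)C | intermediate
5 | methyl (2E,5S)-3,7-dimethyl-5-(triethylsilyloxy)octa-2,6-dienoate | COC(=O)/C=C(\C)C[C@H](O[Si](CC)(CC)CC)C=C(C)C | intermediate
6 | (2E,5S)-3,7-dimethyl-5-(triethylsilyloxy)octa-2,6-dien-1-ol | OC/C=C(\C)C[C@H](O[Si](CC)(CC)CC)C=C(C)C | intermediate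
7 | 4-methyl hydrogen itaconate (4-methoxy-2-methylidene-4-oxobutanoic acid) | COC(=O)CC(=C)C(=O)O | starting material
8 | isobutyl mixed carbonic anhydride of 7 (not isolated) | COC(=O)CC(=C)C(=O)OC(=O)OCC(C)C | intermediate
9 | methyl 3-(hydroxymethyl)but-3-enoate | COC(=O)CC(=C)CO | intermediate
10 | methyl 3-{[(tert-butyldimethylsilyl)oxy]methyl}but-3-enoate | COC(=O)CC(=C)CO[Si](C)(C)C(C)(C)C | intermediate
11 | 3-{[(tert-butyldimethylsilyl)oxy]methyl}but-3-enoic acid | OC(=O)CC(=C)CO[Si](C)(C)C(C)(C)C | intermediate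
12 | (2E,5S)-3,7-dimethyl-5-(triethylsilyloxy)octa-2,6-dien-1-yl 3-{[(tert-butyldimethylsilyl)oxy]methyl}but-3-enoate | C=C(CO[Si](C)(C)C(C)(C)C)CC(=O)OC/C=C(\C)C[C@H](O[Si](CC)(CC)CC)C=C(C)C | intermediate
13 | boron ketene acetal of 12 with the (4R,5R)-diazaborolidine, 2-propenyl group cis to O–B (not isolated) | C=C(CO[Si](C)(C)C(C)(C)C)/C=C(\OB1N(S(=O)(=O)c2cc(C(F)(F)F)cc(C(F)(F)F)c2)[C@H](c2ccccc2)[C@@H](c2ccccc2)N1S(=O)(=O)c1cc(C(F)(F)F)cc(C(F)(F)F)c1)OC/C=C(\C)C[C@H](O[Si](CC)(CC)CC)C=C(C)C | intermediate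
14 | (2S,3S,5S)-3-ethenyl-3,7-dimethyl-2-[3-(tert-butyldimethylsilyloxy)prop-1-en-2-yl]-5-(triethylsilyloxy)oct-6-enoic acid | OC(=O)[C@H](C(=C)CO[Si](C)(C)C(C)(C)C)[C@](C)(C=C)C[C@H](O[Si](CC)(CC)CC)C=C(C)C | intermediate
15 | (2S,3S,5S)-3-ethenyl-3,7-dimethyl-2-[3-(tert-butyldimethylsilyloxy)prop-1-en-2-yl]-5-(triethylsilyloxy)oct-6-en-1-ol | OC[C@H](C(=C)CO[Si](C)(C)C(C)(C)C)[C@](C)(C=C)C[C@H](O[Si](CC)(CC)CC)C=C(C)C | intermediate
16 | (2S,3S,5S)-3-ethenyl-3,7-dimethyl-2-[3-(tert-butyldimethylsilyloxy)prop-1-en-2-yl]-5-(triethylsilyloxy)oct-6-enal (key-step precursor) | O=C[C@H](C(=C)CO[Si](C)(C)C(C)(C)C)[C@](C)(C=C)C[C@H](O[Si](CC)(CC)CC)C=C(C)C | intermediate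
17 | (5S,6R,7S,8S,10S)-15-(tert-butyldimethylsilyloxy)-8-(triethylsilyloxy)elema-1,3,11(13)-trien-6-ol (key-step product) | C=C[C@]1(C)C[C@H](O[Si](CC)(CC)CC)[C@@H](C(C)=C)[C@H](O)[C@@H]1C(=C)CO[Si](C)(C)C(C)(C)C | intermediate
18 | (5S,6R,7R,8S,10S)-6,15-bis(tert-butyldimethylsilyloxy)-8-(triethylsilyloxy)elema-1,3,11(13)-triene | C=C[C@]1(C)C[C@H](O[Si](CC)(CC)CC)[C@@H](C(C)=C)[C@H](O[Si](C)(C)C(C)(C)C)[C@@H]1C(=C)CO[Si](C)(C)C(C)(C)C | intermediate
19 | (5S,6R,7R,8S,10S)-6,15-bis(tert-butyldimethylsilyloxy)-8-(triethylsilyloxy)elema-1,3,11(13)-trien-12-ol (not isolated) | C=C[C@]1(C)C[C@H](O[Si](CC)(CC)CC)[C@@H](C(=C)CO)[C@H](O[Si](C)(C)C(C)(C)C)[C@@H]1C(=C)CO[Si](C)(C)C(C)(C)C | intermediate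
20 | (5S,6R,7R,8S,10S)-6,15-bis(tert-butyldimethylsilyloxy)-8-(triethylsilyloxy)elema-1,3,11(13)-trien-12-al | C=C[C@]1(C)C[C@H](O[Si](CC)(CC)CC)[C@@H](C(=C)C=O)[C@H](O[Si](C)(C)C(C)(C)C)[C@@H]1C(=C)CO[Si](C)(C)C(C)(C)C | intermediate
21 | (5S,6R,7R,8S,10S)-6,15-bis(tert-butyldimethylsilyloxy)-8-hydroxyelema-1,3,11(13)-trien-12-al | C=C[C@]1(C)C[C@H](O)[C@@H](C(=C)C=O)[C@H](O[Si](C)(C)C(C)(C)C)[C@@H]1C(=C)CO[Si](C)(C)C(C)(C)C | intermediate
22 | 3-methylfuran-2(5H)-one | CC1=CCOC1=O | starting material
23 | sodium (2Z)-4-hydroxy-2-methylbut-2-enoate (not isolated) | [Na+].[O-]C(=O)/C(C)=C\CO | intermediate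
24 | (2Z)-4-acetoxy-2-methylbut-2-enoic acid | OC(=O)/C(C)=C\COC(C)=O | intermediate
25 | (2Z)-4-acetoxy-2-methylbut-2-enoic 2,4,6-trichlorobenzoic anhydride (not isolated) | O=C(OC(=O)/C(C)=C\COC(C)=O)c1c(Cl)cc(Cl)cc1Cl | intermediate
26 | (5S,6R,7R,8S,10S)-8-{[(2Z)-4-acetoxy-2-methylbut-2-enoyl]oxy}-6,15-bis(tert-butyldimethylsilyloxy)elema-1,3,11(13)-trien-12-al | C=C[C@]1(C)C[C@H](OC(=O)/C(C)=C\COC(C)=O)[C@@H](C(=C)C=O)[C@H](O[Si](C)(C)C(C)(C)C)[C@@H]1C(=C)CO[Si](C)(C)C(C)(C)C | intermediate
27 | (5S,6R,7R,8S,10S)-8-{[(2Z)-4-acetoxy-2-methylbut-2-enoyl]oxy}-6,15-bis(tert-butyldimethylsilyloxy)elema-1,3,11(13)-trien-12-oic acid | C=C[C@]1(C)C[C@H](OC(=O)/C(C)=C\COC(C)=O)[C@@H](C(=C)C(=O)O)[C@H](O[Si](C)(C)C(C)(C)C)[C@@H]1C(=C)CO[Si](C)(C)C(C)(C)C | intermediate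
28 | (5S,6R,7S,8S,10S)-8-{[(2Z)-4-acetoxy-2-methylbut-2-enoyl]oxy}-6,15-dihydroxyelema-1,3,11(13)-trien-12-oic acid | C=C[C@]1(C)C[C@H](OC(=O)/C(C)=C\COC(C)=O)[C@@H](C(=C)C(=O)O)[C@H](O)[C@@H]1C(=C)CO | target

**Step count and risks**

Total step count: 19. Longest linear sequence: 15 steps (steps 1–4, 8–15, 17–19).

Steps most likely to fail:

1. Step 12 (carbonyl-ene closure). The aluminium-bound intermediate may collapse by chloride capture at C11 instead of hydrogen transfer, or the Lewis acid may ionise the allylic C8 silyl ether or enolise the β,γ-unsaturated aldehyde and so erode C5. The fallback forms the same C6–C7 bond by an intramolecular allylboration that needs no Lewis acid. It sets out from alcohol 15. SeO2 (cat.)/t-BuOOH should oxidise the (E)-methyl of the trisubstituted C7=C11 alkene, the most reactive alkene, to give the (6E)-allylic diol (2S,3S,5S,6E)-3-ethenyl-3,7-dimethyl-2-[3-(tert-butyldimethylsilyloxy)prop-1-en-2-yl]-5-(triethylsilyloxy)oct-6-ene-1,8-diol F1. Methyl chloroformate and pyridine at −40 °C should acylate the unhindered allylic hydroxyl selectively to the allylic methyl carbonate F2. Dess–Martin oxidation of the remaining hindered C6 alcohol gives the carbonate aldehyde F3. Pd2(dba)3 (zerovalent palladium) with B2pin2 then converts the carbonate into the (E)-allyl pinacolboronate F4, which is not isolated: its γ-carbon C7 adds to the C6 aldehyde through a closed chair transition state (E-boronate gives the anti, that is trans C6–O/C7, product in the same ring chair as in step 12). Aqueous work-up returns the route to 17.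

2. Step 9 (boron-mediated Ireland–Claisen). Soft enolisation may give a mixture of ketene-acetal geometries and so scramble C5 relative to C10. The diazaborolidine may also discriminate the two chair faces poorly, or the [3,3] shift to the fully substituted C10 may be too slow at the temperatures the boron enolate tolerates. The fallback is the classical silyl ketene acetal rearrangement with separation of diastereomers. It sets out from ester 12. LiN(i-Pr)2 in THF/DMPU at −78 °C and Me3SiCl give the trimethylsilyl ketene acetal F5 with the 2-propenyl group cis to O–Si, the geometry favoured with the dipolar cosolvent. Warming to room temperature effects the chair rearrangement, and hydrolysis of the silyl ester on work-up gives two acids that share the C5/C10 relative configuration but differ in its sense relative to C8: acid 14 and its (2R,3R,5S) diastereomer F6. They are separated by chromatography and the route is rejoined at 14.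

3. Step 19 (final desilylation). Slow cleavage of the hindered C6 silyl ether under acidic fluoride leaves the freed C6 hydroxyl beside a protonated acrylic acid, which can close to the 6,12-lactone; loss of the acetate is a second possibility. The fallback masks the acid and deprotects with anhydrous, non-acidic fluoride. It sets out from acid 27. DCC/DMAP esterification with 2-(trimethylsilyl)ethanol gives the 2-(trimethylsilyl)ethyl ester F7. Treatment with (Me2N)3S(Me3SiF2) in DMF at 0 °C then removes the ester and both silyl ethers, the acid being released as the unreactive carboxylate before the C6 oxygen is unmasked. Buffered acidification (NaH2PO4, pH 5–6) gives 28.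

Further compounds
F1 | step 12 | (2S,3S,5S,6E)-3-ethenyl-3,7-dimethyl-2-[3-(tert-butyldimethylsilyloxy)prop-1-en-2-yl]-5-(triethylsilyloxy)oct-6-ene-1,8-diol | OC[C@H](C(=C)CO[Si](C)(C)C(C)(C)C)[C@](C)(C=C)C[C@H](O[Si](CC)(CC)CC)/C=C(\C)CO
F2 | step 12 | methyl carbonate of F1 at the allylic (C8 of the chain) hydroxyl | OC[C@H](C(=C)CO[Si](C)(C)C(C)(C)C)[C@](C)(C=C)C[C@H](O[Si](CC)(CC)CC)/C=C(\C)COC(=O)OC
F3 | step 12 | aldehyde from F2 (C1 of the chain oxidised) | O=C[C@H](C(=C)CO[Si](C)(C)C(C)(C)C)[C@](C)(C=C)C[C@H](O[Si](CC)(CC)CC)/C=C(\C)COC(=O)OC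
F4 | step 12 | (E)-allyl pinacolboronate aldehyde from F3 (not isolated) | O=C[C@H](C(=C)CO[Si](C)(C)C(C)(C)C)[C@](C)(C=C)C[C@H](O[Si](CC)(CC)CC)/C=C(\C)CB1OC(C)(C)C(C)(C)O1
F5 | step 9 | trimethylsilyl ketene acetal of 12, 2-propenyl group cis to O–Si | C=C(CO[Si](C)(C)C(C)(C)C)/C=C(\O[Si](C)(C)C)OC/C=C(\C)C[C@H](O[Si](CC)(CC)CC)C=C(C)C
F6 | step 9 | (2R,3R,5S)-3-ethenyl-3,7-dimethyl-2-[3-(tert-butyldimethylsilyloxy)prop-1-en-2-yl]-5-(triethylsilyloxy)oct-6-enoic acid | OC(=O)[C@@H](C(=C)CO[Si](C)(C)C(C)(C)C)[C@@](C)(C=C)C[C@H](O[Si](CC)(CC)CC)C=C(C)C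
F7 | step 19 | 2-(trimethylsilyl)ethyl ester of 27 | C=C[C@]1(C)C[C@H](OC(=O)/C(C)=C\COC(C)=O)[C@@H](C(=C)C(=O)OCC[Si](C)(C)C)[C@H](O[Si](C)(C)C(C)(C)C)[C@@H]1C(=C)CO[Si](C)(C)C(C)(C)C
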